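**Plan**
1. Retrosynthesis: the ester C10–O bond is cut first, giving acid 19 and the 8,10-epoxy-7-ol 32 of the iridoid half. In the guaiane acid the C6–C7 and C1–C5 bonds are then cut together.
2. Enabling feature: in the cyclohepta-1,3-diene ring of the acid the diene C7=C8–C9=C10 is flanked by three contiguous sp3 carbons (C6, C5, C1), and C1/C5 are bridged by C2–C4 of the cyclopentane. This is the imprint of a [5+2] union of a C7–C8–C9–C10–C1 unit (a 3-acyloxy-1,4-enyne) with the C5=C6 vinyl group on the C2–C4 tether.
3. Forward, acid: (R)-β-citronellene → ynoate → Z-configured Baylis–Hillman-type enyne carbinol → aroyl ester. One rhodium-catalysed step closes the five- and the seven-membered ring together. The migrated C8 aroyloxy group (the activating helper) is then removed via the dienyl triflate.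
4. Forward, iridoid half: (S)-carvone → cis-carveol → oxidative ring cleavage and aldol re-closure to the cyclopentene → δ-lactone ring by ene-chlorination and O-alkylation → deconjugation → directed epoxidation.
5. Stereochemistry: C4 comes from citronellene; C1 and C5 from the C9 carbinol (CBS reduction) by transfer of chirality and cis insertion. Iridoid C5 comes from carvone, C7 from the Luche reduction, C9 from kinetic protonation, C8 from hydroxyl-directed epoxidation.
6. The halves are joined last by Ti(OiPr)4-mediated attack of the acid on C10 of the epoxy alcohol, which also frees the C8 hydroxyl.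

Key step: step 9

Remark (numbering): guaiane numbering is used for the acid half (C1/C5 ring fusion, C15 methyl on C4, isopropyl on C7, carboxyl C14 on C10). Iridoid numbering is used for the lactone half (C1 lactone carbonyl, O2, C3, C4 with exocyclic C11, C5, C6, C7, C8 bearing C10, C9).
Remark (assumption): the rhodium cycloisomerisation is assumed to follow the anti relationship between leaving oxygen and incoming metal that underlies chirality transfer from enantioenriched 3-acyloxy-1,4-enynes; the (9S) carbinol and the Z-alkene are chosen on that basis.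
Remark (assumption): 4-methylpent-2-ynal is made (step 4) and not bought; (R)-β-citronellene, 3-methylbut-1-yne and (S)-carvone are the commercial starting materials.

**Guaiane acid**

Step 1
Reactants: 1 (R)-β-citronellene
Product: 3 (R)-4-methylhex-5-enal, via trisubstituted epoxide 2 (not isolated)
Conditions: mCPBA, CH2Cl2, 0 °C; then H5IO6, THF/H2O, 0 °C to rt
Reagents that add atoms: 3-chloroperoxybenzoic acid, OOC(=O)c1cccc(Cl)c1
Why: Prilezhaev epoxidation is much faster at the electron-rich trisubstituted alkene than at the vinyl group, and periodic acid then hydrolyses and cleaves the epoxide (glycol cleavage) to the aldehyde without touching the stereocentre.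

Step 2
Reactants: 3 (R)-4-methylhex-5-enal
Product: 4 (5R)-1,1-dibromo-5-methylhepta-1,6-diene
Conditions: CBr4, PPh3, CH2Cl2, 0 °C
Reagents that add atoms: carbon tetrabromide, BrC(Br)(Br)Br
Why: Corey–Fuchs dibromoolefination (Wittig-type reaction of the ylide formed in the flask) is reliable for unhindered aldehydes and leaves the remote vinyl group alone.

Step 3
Reactants: 4 (5R)-1,1-dibromo-5-methylhepta-1,6-diene
Product: 6 methyl (6R)-6-methyloct-7-en-2-ynoate, via lithium acetylide 5 (not isolated)
Conditions: n-BuLi (2.1 equiv), THF, −78 to 0 °C; then ClCO2Me, −78 °C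
Reagents that add atoms: methyl chloroformate, COC(Cl)=O
Why: Second stage of the Corey–Fuchs sequence, in which bromine–lithium exchange and Fritsch–Buttenberg–Wiechell rearrangement give the lithium acetylide that is acylated by the chloroformate.

Step 4
Reactants: 7 3-methylbut-1-yne
Product: 9 4-methylpent-2-ynal, via lithium acetylide 8 (not isolated)
Conditions: n-BuLi, THF, −40 °C; DMF; then inverse quench into aq. KH2PO4
Reagents that add atoms: N,N-dimethylformamide, CN(C)C=O
Why: Formylation of a lithium acetylide with DMF, the buffered inverse quench releasing the ynal without conjugate addition of dimethylamine.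

Step 5
Reactants: 6 methyl (6R)-6-methyloct-7-en-2-ynoate; 9 4-methylpent-2-ynal
Product: 11 methyl (2Z,6R)-2-[(1RS)-1-hydroxy-4-methylpent-2-yn-1-yl]-6-methylocta-2,7-dienoate, via vinylalane 10 (not isolated)
Conditions: i-Bu2AlH, N-methylmorpholine N-oxide, THF, 0 °C; then 9, 0 °C to rt; aq. potassium sodium tartrate
Reagents that add atoms: none
Why: Vinylalumination, in which syn-hydroalumination of the ynoate puts aluminium on the α-carbon cis to the β-hydrogen and addition to the aldehyde with retention should give the Baylis–Hillman-type adduct with the chain cis to the ester (Z), the carbinol centre being left uncontrolled and reset in steps 6 and 7.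

Step 6
Reactants: 11 methyl (2Z,6R)-2-[(1RS)-1-hydroxy-4-methylpent-2-yn-1-yl]-6-methylocta-2,7-dienoate
Product: 12 methyl (2Z,6R)-6-methyl-2-(4-methylpent-2-ynoyl)octa-2,7-dienoate
Conditions: Dess–Martin periodinane, NaHCO3, CH2Cl2, 0 °C
Reagents that add atoms: none
Why: Dess–Martin oxidation of a doubly activated (allylic and propargylic) secondary alcohol under buffered conditions that should leave the alkene geometry intact.

Step 7
Reactants: 12 methyl (2Z,6R)-6-methyl-2-(4-methylpent-2-ynoyl)octa-2,7-dienoate
Product: 13 methyl (2Z,6R)-2-[(1S)-1-hydroxy-4-methylpent-2-yn-1-yl]-6-methylocta-2,7-dienoate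
Conditions: (R)-2-methyl-CBS-oxazaborolidine (0.5 equiv), catecholborane, toluene, −78 °C
Reagents that add atoms: none
Why: Corey–Bakshi–Shibata reduction, in which the linear alkynyl group should act as the small and the α-branched alkenyl group as the large substituent, so that the (R)-catalyst is expected to give the (S)-carbinol (the antipodal catalyst would be used should the sense prove opposite).

Step 8
Reactants: 13 methyl (2Z,6R)-2-[(1S)-1-hydroxy-4-methylpent-2-yn-1-yl]-6-methylocta-2,7-dienoate
Product: 14 methyl (2Z,6R)-2-[(1S)-1-{[4-(dimethylamino)benzoyl]oxy}-4-methylpent-2-yn-1-yl]-6-methylocta-2,7-dienoate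
Conditions: 4-(dimethylamino)benzoyl chloride, Et3N, DMAP (cat.), CH2Cl2, 0 °C to rt
Reagents that add atoms: 4-(dimethylamino)benzoyl chloride, CN(C)c1ccc(cc1)C(Cl)=O
Why: DMAP-catalysed acylation of a secondary alcohol with retention, the electron-rich aroyl group being chosen because its carbonyl oxygen is the best nucleophile for the later 1,2-shift onto an internal alkyne.

Step 9
Reactants: 14 methyl (2Z,6R)-2-[(1S)-1-{[4-(dimethylamino)benzoyl]oxy}-4-methylpent-2-yn-1-yl]-6-methylocta-2,7-dienoate
Product: 15 methyl (1S,4R,5R)-8-{[4-(dimethylamino)benzoyl]oxy}guaia-7,9-dien-14-oate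
Conditions: [Rh(cod)2]BF4 (10 mol %), P(4-CF3C6H4)3 (20 mol %), ClCH2CH2Cl, 60–80 °C
Reagents that add atoms: none
Why: Cationic monovalent rhodium binds the 1,4-enyne, the carbonyl oxygen of the aroyl ester adds to C8 anti to the metal and the C9–O bond breaks (1,2-acyloxy migration, the first stage of a Rautenstrauch rearrangement) as rhodium bonds to C1, giving a rhodacyclohexadiene (Rh–C7=C8(OAr)–C9=C10–C1); the tethered vinyl group then inserts into the Rh–C1 bond and C(sp2)–C(sp3) reductive elimination joins C7 to C6. The closest known reaction type is the rhodium-catalysed intramolecular [5+2] cycloaddition of 3-acyloxy-1,4-enynes with tethered alkenes or alkynes (more remotely, the vinylcyclopropane–alkene [5+2]). The cyclopentane closes by 5-exo-trig migratory insertion (C1–C5) and the cycloheptadiene by reductive elimination from an eight-membered rhodacycle (C6–C7). C1 is controlled by the C9 carbinol centre through an anti SN2′-type transfer of chirality (rhodium enters C1 on the face opposite the leaving oxygen, in the conformer free of allylic 1,3-strain that the Z-alkene allows); C5 is controlled by the suprafacial insertion across the three-carbon tether, which enforces the cis ring fusion; C4 is carried from citronellene, and the (9S,Z) combination is chosen so that H1 and H5 fall on the face of H4. The step needs the 1,2- and not the 1,3-acyloxy shift at an internal alkyne and the [5+2] and not the Rautenstrauch cyclopentenone closure, which the electron-rich aroyl group, the electron-poor phosphine and the proximity of the tethered alkene are meant to secure; it also needs carbinol control to override the modest preference of the C4 methyl group for the convex face.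

Step 10
Reactants: 15 methyl (1S,4R,5R)-8-{[4-(dimethylamino)benzoyl]oxy}guaia-7,9-dien-14-oate
Product: 17 methyl (1S,4R,5R)-8-{[(trifluoromethyl)sulfonyl]oxy}guaia-7,9-dien-14-oate, via potassium dienolate 16 (not isolated)
Conditions: KOMe, THF/DMF, −40 to 0 °C; then PhNTf2, −78 °C to rt
Reagents that add atoms: N-phenylbis(trifluoromethanesulfonimide), O=S(=O)(N(c1ccccc1)S(=O)(=O)C(F)(F)F)C(F)(F)F
Why: Methoxide cleaves the dienyl (enol) ester to release the cross-conjugated dienolate regiospecifically (attack on the C14 methyl ester is degenerate), and O-sulfonylation with PhNTf2 gives the dienyl triflate without the free ketone, and with it the C1 centre, being exposed to base.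

Step 11
Reactants: 17 methyl (1S,4R,5R)-8-{[(trifluoromethyl)sulfonyl]oxy}guaia-7,9-dien-14-oate
Product: 18 methyl (1S,4R,5R)-guaia-7,9-dien-14-oate
Conditions: Pd(OAc)2 (5 mol %), PPh3, HCO2H, Et3N, DMF, 60 °C
Reagents that add atoms: none
Why: Palladium-catalysed formate reduction of an alkenyl triflate (oxidative addition to zerovalent palladium, formate exchange, decarboxylation, reductive elimination) replaces the C8 oxygen by hydrogen with both double bonds kept in place.

Step 12
Reactants: 18 methyl (1S,4R,5R)-guaia-7,9-dien-14-oate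
Product: 19 (1S,4R,5R)-guaia-7,9-dien-14-oic acid
Conditions: LiOH, THF/MeOH/H2O, 40 °C; then aq. HCl
Reagents that add atoms: lithium hydroxide, [Li+].[OH-]
Why: Saponification of the methyl ester, in which none of the three stereocentres is α to the carboxyl group and the ring-fusion C1–H is not vinylogously acidic, so no epimerisation is expected.

**Iridoid half**

Step 13
Reactants: 20 (S)-carvone
Product: 21 (1S,5S)-2-methyl-5-(prop-1-en-2-yl)cyclohex-2-en-1-ol (cis-carveol)
Conditions: NaBH4, CeCl3·7H2O, MeOH, −78 to 0 °C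
Reagents that add atoms: none
Why: Luche reduction, a 1,2-selective hydride addition in which axial attack should give the cis-alcohol (new centre S, hydroxyl cis to the isopropenyl group).

Step 14
Reactants: 21 cis-carveol
Product: 22 cis-carveol 2,3-epoxide (oxirane oxygen cis to the hydroxyl and to the isopropenyl group)
Conditions: VO(acac)2 (2 mol %), t-BuOOH, CH2Cl2, 0 °C to rt
Reagents that add atoms: tert-butyl hydroperoxide, CC(C)(C)OO
Why: Hydroxyl-directed vanadium-catalysed epoxidation is confined to the allylic alkene and delivers oxygen syn to the hydroxyl, so the isopropenyl group is untouched.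

Step 15
Reactants: 22 cis-carveol 2,3-epoxide
Product: 23 tert-butyldimethylsilyl ether of 22
Conditions: TBSCl, imidazole, DMF, rt
Reagents that add atoms: tert-butyldimethylsilyl chloride, CC(C)(C)[Si](C)(C)Cl
Why: Standard silylation that masks the carbinol during the glycol cleavage and the enolate chemistry that follow.

Step 16
Reactants: 23 silyl ether of cis-carveol 2,3-epoxide
Product: 24 (3R,5S)-5-[(tert-butyldimethylsilyl)oxy]-6-oxo-3-(prop-1-en-2-yl)heptanal
Conditions: H5IO6, THF/H2O, 0 °C to rt
Reagents that add atoms: water, O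
Why: Periodic acid opens the trisubstituted epoxide to the diol and cleaves it (Malaprade-type glycol cleavage) to the keto aldehyde, leaving both stereocentres and the isopropenyl group untouched.

Step 17
Reactants: 24 (3R,5S)-5-[(tert-butyldimethylsilyl)oxy]-6-oxo-3-(prop-1-en-2-yl)heptanal
Product: 25 (3S,5S)-3-[(tert-butyldimethylsilyl)oxy]-2-methyl-5-(prop-1-en-2-yl)cyclopent-1-ene-1-carbaldehyde
Conditions: piperidine (cat.), AcOH (cat.), toluene, rt to 40 °C
Reagents that add atoms: none
Why: Intramolecular aldol condensation through the enamine of the aldehyde (5-exo attack on the methyl ketone, then dehydration), the mode known for 6-oxoheptanals of this type, under mild amine–acid catalysis meant to avoid epimerisation α to the ketone.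

Step 18
Reactants: 25 (3S,5S)-3-[(tert-butyldimethylsilyl)oxy]-2-methyl-5-(prop-1-en-2-yl)cyclopent-1-ene-1-carbaldehyde
Product: 26 (3S,5S)-3-[(tert-butyldimethylsilyl)oxy]-2-methyl-5-(prop-1-en-2-yl)cyclopent-1-ene-1-carboxylic acid
Conditions: NaClO2, NaH2PO4, 2-methylbut-2-ene, t-BuOH/H2O, 0 °C to rt
Reagents that add atoms: sodium chlorite, [Na+].[O-]Cl=O
Why: Pinnick oxidation of the enal, with a hypochlorite scavenger that protects the isopropenyl group.

Step 19
Reactants: 26 (3S,5S)-3-[(tert-butyldimethylsilyl)oxy]-2-methyl-5-(prop-1-en-2-yl)cyclopent-1-ene-1-carboxylic acid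
Product: 28 (4aS,6S)-6-[(tert-butyldimethylsilyl)oxy]-7-methyl-4-methylidene-4,4a,5,6-tetrahydrocyclopenta[c]pyran-1(3H)-one, via allylic chloride 27 (not isolated)
Conditions: Ca(OCl)2, CO2 (solid), CH2Cl2/H2O, 0 °C; then K2CO3, DMF, rt
Reagents that add atoms: none
Why: Ene-type allylic chlorination by hypochlorous acid should occur only at the electron-rich 1,1-disubstituted alkene with shift of the double bond, and the carboxylate then closes the δ-lactone by 6-exo-tet SN2 displacement of the allylic chloride.

Step 20
Reactants: 28 (4aS,6S)-6-[(tert-butyldimethylsilyl)oxy]-7-methyl-4-methylidene-4,4a,5,6-tetrahydrocyclopenta[c]pyran-1(3H)-one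
Product: 30 (4aR,6S,7aR)-6-[(tert-butyldimethylsilyl)oxy]-4,7-dimethylidenehexahydrocyclopenta[c]pyran-1(3H)-one, via lithium dienolate 29 (not isolated)
Conditions: LiN(i-Pr)2, THF/DMPU, −78 °C; then AcOH in THF, −78 °C
Reagents that add atoms: none
Why: Kinetic deconjugation, in which γ-deprotonation at the C10 methyl group (held syn to the carbonyl) gives the extended enolate and kinetic α-protonation at C9 from the face opposite the C7 silyloxy group should give the β,γ-unsaturated cis-fused lactone (new centre C9, R).

Step 21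
Reactants: 30 (4aR,6S,7aR)-6-[(tert-butyldimethylsilyl)oxy]-4,7-dimethylidenehexahydrocyclopenta[c]pyran-1(3H)-one
Product: 31 (4aR,6S,7aR)-6-hydroxy-4,7-dimethylidenehexahydrocyclopenta[c]pyran-1(3H)-one
Conditions: HF·pyridine, THF/pyridine, 0 °C to rt
Reagents that add atoms: none
Why: Fluoride-mediated desilylation under mildly acidic conditions that should not re-conjugate the β,γ-unsaturated lactone.

Step 22
Reactants: 31 (4aR,6S,7aR)-6-hydroxy-4,7-dimethylidenehexahydrocyclopenta[c]pyran-1(3H)-one
Product: 32 (5R,7S,8S,9R)-8,10-epoxide of 31 (oxirane oxygen cis to the C7 hydroxyl)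
Conditions: VO(acac)2 (3 mol %), t-BuOOH, CH2Cl2, 0 °C to rt
Reagents that add atoms: tert-butyl hydroperoxide, CC(C)(C)OO
Why: Vanadium-catalysed hydroxyl-directed epoxidation acts only on the allylic 8(10)-alkene and should place the oxirane oxygen on the face of the C7 hydroxyl (C8 becomes S), leaving the 4(11)-alkene.

**Union**

Step 23
Reactants: 19 (1S,4R,5R)-guaia-7,9-dien-14-oic acid; 32 (5R,7S,8S,9R)-8,10-epoxy-7-hydroxy lactone
Product: 33 nardostachysin
Conditions: Ti(OiPr)4 (1.5 equiv), CH2Cl2, rt; aq. tartaric acid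
Reagents that add atoms: none
Why: Ti(OiPr)4-mediated opening of a 2,3-epoxy alcohol by a carboxylic acid, in which the titanium alkoxide of the C7 hydroxyl activates the oxirane and the carboxylate attacks the remote primary C10 (SN2), forming the ester and freeing the tertiary C8 hydroxyl with retention at C8.

**Compound list**
1 | (R)-β-citronellene, (3R)-3,7-dimethylocta-1,6-diene | C=C[C@H](C)CCC=C(C)C | starting material
2 | 2,2-dimethyl-3-[(3R)-3-methylpent-4-en-1-yl]oxirane (both oxirane epimers) | C=C[C@H](C)CCC1OC1(C)C | intermediate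
3 | (R)-4-methylhex-5-enal | C=C[C@H](C)CCC=O | intermediate
4 | (5R)-1,1-dibromo-5-methylhepta-1,6-diene | C=C[C@H](C)CCC=C(Br)Br | intermediate
5 | lithium (5R)-5-methylhept-6-en-1-yn-1-ide | C=C[C@H](C)CCC#C[Li] | intermediate
6 | methyl (6R)-6-methyloct-7-en-2-ynoate | C=C[C@H](C)CCC#CC(=O)OC | intermediate
7 | 3-methylbut-1-yne | CC(C)C#C | starting material
8 | lithium 3-methylbut-1-yn-1-ide | CC(C)C#C[Li] | intermediate
9 | 4-methylpent-2-ynal | CC(C)C#CC=O | intermediate
10 | methyl (2E,6R)-2-[bis(2-methylpropyl)alumanyl]-6-methylocta-2,7-dienoate (aluminium cis to the β-hydrogen) | C=C[C@H](C)CC/C=C(/[Al](CC(C)C)CC(C)C)C(=O)OC | intermediate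
11 | methyl (2Z,6R)-2-[(1RS)-1-hydroxy-4-methylpent-2-yn-1-yl]-6-methylocta-2,7-dienoate | C=C[C@H](C)CC/C=C(/C(O)C#CC(C)C)C(=O)OC | intermediate
12 | methyl (2Z,6R)-6-methyl-2-(4-methylpent-2-ynoyl)octa-2,7-dienoate | C=C[C@H](C)CC/C=C(/C(=O)C#CC(C)C)C(=O)OC | intermediate
13 | methyl (2Z,6R)-2-[(1S)-1-hydroxy-4-methylpent-2-yn-1-yl]-6-methylocta-2,7-dienoate | C=C[C@H](C)CC/C=C(/[C@@H](O)C#CC(C)C)C(=O)OC | intermediate
14 | methyl (2Z,6R)-2-[(1S)-1-{[4-(dimethylamino)benzoyl]oxy}-4-methylpent-2-yn-1-yl]-6-methylocta-2,7-dienoate | C=C[C@H](C)CC/C=C(/[C@@H](OC(=O)c1ccc(N(C)C)cc1)C#CC(C)C)C(=O)OC | intermediate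
15 | methyl (1S,4R,5R)-8-{[4-(dimethylamino)benzoyl]oxy}guaia-7,9-dien-14-oate (cis-fused, H1, H4 and H5 on one face) | COC(=O)C1=CC(OC(=O)c2ccc(N(C)C)cc2)=C(C(C)C)C[C@@H]2[C@H](C)CC[C@H]12 | intermediate
16 | potassium 7(8)-dienolate of methyl (1S,4R,5R)-8-oxoguai-9-en-14-oate | COC(=O)C1=CC([O-])=C(C(C)C)C[C@@H]2[C@H](C)CC[C@H]12.[K+] | intermediate
17 | methyl (1S,4R,5R)-8-{[(trifluoromethyl)sulfonyl]oxy}guaia-7,9-dien-14-oate | COC(=O)C1=CC(OS(=O)(=O)C(F)(F)F)=C(C(C)C)C[C@@H]2[C@H](C)CC[C@H]12 | intermediate
18 | methyl (1S,4R,5R)-guaia-7,9-dien-14-oate | COC(=O)C1=CC=C(C(C)C)C[C@@H]2[C@H](C)CC[C@H]12 | intermediate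
19 | (1S,4R,5R)-guaia-7,9-dien-14-oic acid, (3R,3aR,8aS)-3-methyl-5-(propan-2-yl)-1,2,3,3a,4,8a-hexahydroazulene-8-carboxylic acid | OC(=O)C1=CC=C(C(C)C)C[C@@H]2[C@H](C)CC[C@H]12 | intermediate
20 | (S)-carvone | CC1=CC[C@@H](CC1=O)C(C)=C | starting material
21 | (1S,5S)-2-methyl-5-(prop-1-en-2-yl)cyclohex-2-en-1-ol (cis-carveol) | CC1=CC[C@@H](C[C@@H]1O)C(C)=C | intermediate
22 | cis-carveol 2,3-epoxide, oxirane oxygen cis to OH and to isopropenyl | C[C@]12[C@H](O1)C[C@@H](C[C@@H]2O)C(C)=C | intermediate
23 | tert-butyldimethylsilyl ether of 22 | C[C@]12[C@H](O1)C[C@@H](C[C@@H]2O[Si](C)(C)C(C)(C)C)C(C)=C | intermediate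
24 | (3R,5S)-5-[(tert-butyldimethylsilyl)oxy]-6-oxo-3-(prop-1-en-2-yl)heptanal | CC(=O)[C@@H](O[Si](C)(C)C(C)(C)C)C[C@H](CC=O)C(C)=C | intermediate
25 | (3S,5S)-3-[(tert-butyldimethylsilyl)oxy]-2-methyl-5-(prop-1-en-2-yl)cyclopent-1-ene-1-carbaldehyde | CC1=C(C=O)[C@@H](C[C@@H]1O[Si](C)(C)C(C)(C)C)C(C)=C | intermediate
26 | (3S,5S)-3-[(tert-butyldimethylsilyl)oxy]-2-methyl-5-(prop-1-en-2-yl)cyclopent-1-ene-1-carboxylic acid | CC1=C(C(=O)O)[C@@H](C[C@@H]1O[Si](C)(C)C(C)(C)C)C(C)=C | intermediate
27 | (3S,5R)-3-[(tert-butyldimethylsilyl)oxy]-5-(3-chloroprop-1-en-2-yl)-2-methylcyclopent-1-ene-1-carboxylic acid | CC1=C(C(=O)O)[C@@H](C[C@@H]1O[Si](C)(C)C(C)(C)C)C(=C)CCl | intermediate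
28 | (4aS,6S)-6-[(tert-butyldimethylsilyl)oxy]-7-methyl-4-methylidene-4,4a,5,6-tetrahydrocyclopenta[c]pyran-1(3H)-one | C=C1COC(=O)C2=C(C)[C@@H](O[Si](C)(C)C(C)(C)C)C[C@@H]12 | intermediate
29 | lithium dienolate of 28 (C1–O enolate, C9=C1 and C8=C10) | C=C1COC([O-])=C2C(=C)[C@@H](O[Si](C)(C)C(C)(C)C)C[C@@H]12.[Li+] | intermediate
30 | (4aR,6S,7aR)-6-[(tert-butyldimethylsilyl)oxy]-4,7-dimethylidenehexahydrocyclopenta[c]pyran-1(3H)-one | C=C1COC(=O)[C@@H]2[C@H]1C[C@H](O[Si](C)(C)C(C)(C)C)C2=C | intermediate
31 | (4aR,6S,7aR)-6-hydroxy-4,7-dimethylidenehexahydrocyclopenta[c]pyran-1(3H)-one | C=C1COC(=O)[C@@H]2[C@H]1C[C@H](O)C2=C | intermediate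
32 | (5R,7S,8S,9R)-8,10-epoxy-7-hydroxy lactone (spiro-oxirane of 31, oxirane oxygen cis to the C7 hydroxyl) | C=C1COC(=O)[C@@H]2[C@H]1C[C@H](O)[C@@]23CO3 | intermediate
33 | nardostachysin | C=C1COC(=O)[C@@H]2[C@H]1C[C@H](O)[C@@]2(O)COC(=O)C1=CC=C(C(C)C)C[C@@H]2[C@H](C)CC[C@H]12 | target

Total step count: 23
Longest linear sequence: 12 steps (steps 1–3, 5–12 and 23)

**Steps most likely to fail**

Step 9. What may go wrong: the acyloxy group may undergo the 1,3-shift to an allenyl ester in place of the 1,2-shift; the rhodium may fail to engage the electron-poor, ester-bearing alkene, so that cyclometalation stalls or the Rautenstrauch path takes over; or transfer of chirality may be eroded. Fallback (sets out from 13, returns at 19): the five-carbon partner is changed from the acrylate type to the allylic silyl ether type of the parent reaction. C14 is carried at the alcohol level through ring formation and deoxygenation and oxidised only afterwards, which also allows cleavage of the dienyl ester by MeLi. The sequence would run as follows: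
- Reduction of the ester of 13 with i-Bu2AlH would give the diol (2E,6R)-2-[(1S)-1-hydroxy-4-methylpent-2-yn-1-yl]-6-methylocta-2,7-dien-1-ol F1.
- Selective silylation of the primary hydroxyl (TBSCl, imidazole) would give the silyl ether F2.
- Acylation with 4-(dimethylamino)benzoyl chloride would give the propargylic ester F3.
- The same rhodium-catalysed [5+2] cycloisomerisation would give the bicyclic dienyl ester F4.
- MeLi would cleave F4 to the lithium dienolate F5, and PhNTf2 would convert this to the dienyl triflate F6.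
- Pd(OAc)2/PPh3/HCO2H/Et3N would give the silyl ether of the dienol F7, and Bu4NF the dienol (1S,4R,5R)-guaia-7,9-dien-14-ol F8.
- MnO2 would give the dienal F9, and Pinnick oxidation would give acid 19.

Step 20. What may go wrong: γ-deprotonation may take place at the oxygen-bearing C7–H in place of the C10 methyl group; or the extended enolate may be protonated at C10 (return to 28) or from the wrong face at C9. Fallback (sets out from 28, returns at 30): the anionic deconjugation is replaced by a photochemical one. Irradiation at 254 nm in MeCN with a catalytic weak base (1,2-dimethylimidazole) would cause photoenolisation by a [1,5]-hydrogen shift from the C10 methyl group, the only γ-hydrogens held next to the carbonyl oxygen. This would give the dienol F10, and base-catalysed ketonisation of F10 at C9 from the open face would give 30 without any strong base.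

Step 23. What may go wrong: the carboxylic acid may open the oxirane slowly or at the tertiary C8; Ti(OiPr)4 may transesterify the lactone; or the acyl group may migrate to the C7 or C8 oxygen. Fallback (sets out from 31, returns at 33): the ester bond is made by acylation and not by epoxide opening. Hydroxyl-directed dihydroxylation of 31 (OsO4, TMEDA, CH2Cl2, −78 °C, reductive work-up), with delivery syn to the C7 hydroxyl, would give the triol (5R,7S,8S,9R)-7,8,10-trihydroxy lactone F11. Acid 19 would be activated as the mixed anhydride with 2,4,6-trichlorobenzoic acid F12 (2,4,6-trichlorobenzoyl chloride, Et3N; Yamaguchi esterification). With DMAP, F12 would acylate the primary C10 hydroxyl of F11 selectively to give 33.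

**Further compounds**
F1 | step 9 | (2E,6R)-2-[(1S)-1-hydroxy-4-methylpent-2-yn-1-yl]-6-methylocta-2,7-dien-1-ol | C=C[C@H](C)CC/C=C(/[C@@H](O)C#CC(C)C)CO
F2 | step 9 | primary tert-butyldimethylsilyl ether of F1 | C=C[C@H](C)CC/C=C(/[C@@H](O)C#CC(C)C)CO[Si](C)(C)C(C)(C)C
F3 | step 9 | 4-(dimethylamino)benzoate of F2 | C=C[C@H](C)CC/C=C(/[C@@H](OC(=O)c1ccc(N(C)C)cc1)C#CC(C)C)CO[Si](C)(C)C(C)(C)C
F4 | step 9 | (1S,4R,5R)-14-[(tert-butyldimethylsilyl)oxy]guaia-7,9-dien-8-yl 4-(dimethylamino)benzoate | CC(C)(C)[Si](C)(C)OCC1=CC(OC(=O)c2ccc(N(C)C)cc2)=C(C(C)C)C[C@@H]2[C@H](C)CC[C@H]12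
F5 | step 9 | lithium 7(8)-dienolate from F4 | CC(C)(C)[Si](C)(C)OCC1=CC([O-])=C(C(C)C)C[C@@H]2[C@H](C)CC[C@H]12.[Li+]
F6 | step 9 | (1S,4R,5R)-14-[(tert-butyldimethylsilyl)oxy]guaia-7,9-dien-8-yl trifluoromethanesulfonate | CC(C)(C)[Si](C)(C)OCC1=CC(OS(=O)(=O)C(F)(F)F)=C(C(C)C)C[C@@H]2[C@H](C)CC[C@H]12
F7 | step 9 | tert-butyldimethylsilyl ether of (1S,4R,5R)-guaia-7,9-dien-14-ol | CC(C)(C)[Si](C)(C)OCC1=CC=C(C(C)C)C[C@@H]2[C@H](C)CC[C@H]12
F8 | step 9 | (1S,4R,5R)-guaia-7,9-dien-14-ol | OCC1=CC=C(C(C)C)C[C@@H]2[C@H](C)CC[C@H]12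
F9 | step 9 | (1S,4R,5R)-guaia-7,9-dien-14-al | O=CC1=CC=C(C(C)C)C[C@@H]2[C@H](C)CC[C@H]12
F10 | step 20 | dienol of 28 (C1 hydroxyl, C9=C1 and C8=C10) | C=C1COC(O)=C2C(=C)[C@@H](O[Si](C)(C)C(C)(C)C)C[C@@H]12
F11 | step 23 | (4aR,6S,7S,7aR)-6,7-dihydroxy-7-(hydroxymethyl)-4-methylidenehexahydrocyclopenta[c]pyran-1(3H)-one | C=C1COC(=O)[C@@H]2[C@H]1C[C@H](O)[C@@]2(O)CO
F12 | step 23 | mixed anhydride of 19 with 2,4,6-trichlorobenzoic acid | O=C(OC(=O)c1c(Cl)cc(Cl)cc1Cl)C1=CC=C(C(C)C)C[C@@H]2[C@H](C)CC[C@H]12
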